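Product forms here in one step per hand: each turn uses one reagent and one substrate and returns the free catalyst.

| flask | left-handed substrate | right-handed substrate | reagent | free catalyst | racemization catalyst | remark | time |
|---|---|---|---|---|---|---|---|
| north-east | 1 M | 1 M | 2 M (fed, over 4.0 min) | 2.4 mM | 10 mM | run made earlier; the fed solution adds 0.10 times the starting volume |  |
| flask | 1.0 M | 1.0 M | 2.00 M (fed, over 4.0 min) | 2.4 mM | 5.0 mM | the fed solution adds 0.10 times the starting volume | 15 min |

- north-east (time / min: left-handed product / %, right-handed product / %): 0.833: 1.0, 0.8; 2.00: 8.3, 3.3; 2.50: 9.8, 3.9; 4.00: 22.5, 9.9; 5.00: 25.4, 15.4

(readings scatter by 1 percentage point)

- free catalyst is single-handed; left-handed substrate and right-handed substrate are mirror images of each other, charged as a racemate, each of them at the stated concentration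
- charges are per starting volume, the dose included; the dosed solution carries all of it
- on the list of suspects stand: left-handed substrate + racemization catalyst <-> right-handed substrate + racemization catalyst; reagent + free catalyst + right-handed substrate -> free catalyst + right-handed product; 2 racemization catalyst -> spent catalyst; reagent + free catalyst + left-handed substrate -> free catalyst + left-handed product
- the reaction counts as stopped when no species that holds the left-handed substrate and right-handed substrate together changes by six tenths of a point or more over the second half of the time
- no earlier run changes the charge of racemization catalyst; that part of a forecast is a guess

1. which holds at 15 min: what has brought the reaction to rest, or that it has not come to rest (all of the left-handed substrate has reacted / the reagent has run out first / it is still moving / no working catalyst is left / forward and back rates have come level)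
2. how much left-handed product there is at 15 min, in percent of the left-handed substrate and right-handed substrate together charged
3. how much right-handed product there is at 15 min, in percent of the left-handed substrate and right-handed substrate together charged
4. how much right-handed substrate there is at 15 min, in percent of the left-handed substrate and right-handed substrate together charged

In this flask the reagent charge equals both substrates together, so neither is the limiting reagent, and after the feed ends at 4.0 min reagent left equals substrate left. Let f be that remainder, as a share of the substrates charged. Lumping both hands as one substrate, the rate then goes with f squared, so the reciprocal of f climbs steadily with time. The north-east run has f at 67.6% at 4.00 min and 59.2% at 5.00 min, so I read a climb of 0.210 min⁻¹, with the scatter of those readings in it.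

My number is N = 2.31, the time after the feed counted in second-order half-lives of a full charge. Taking the end-of-feed f from that run, since feed and free catalyst match, N leaves f at 26.4% at 15 min. At 7.50 min f stands at 45.2%, so it falls 19 percentage points over the second half of the time, and I call the flask still moving.

N counts both hands together; the split takes a selectivity factor, the ratio of the logarithms of what is left of each hand, which the same readings put at 2.22. This gives right-handed substrate 19.9%, left-handed product 43.5% and right-handed product 30.1%. I leave racemization out of this, and what the halved racemization catalyst charge does is a guess.

The forecast says it is still moving, with 44.5% left-handed product, 29.5% right-handed product and 20% right-handed substrate, on the ground that “the reaction slows but does not stop”.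

The flask gives it is still moving, with 44.4% left-handed product, 29.3% right-handed product and 19.0% right-handed substrate.

    left-handed substrate + racemization catalyst ⇌ right-handed substrate + racemization catalyst, rate k1*[racemization catalyst]*[left-handed substrate] forward; the back reaction follows from the equilibrium constant (k = 1.10 M⁻¹ s⁻¹)
    reagent + free catalyst + right-handed substrate → free catalyst + right-handed product (k = 0.630 M⁻² s⁻¹)
    2 racemization catalyst → spent catalyst (k = 6.60 M⁻¹ s⁻¹)
    reagent + free catalyst + left-handed substrate → free catalyst + left-handed product (k = 1.40 M⁻² s⁻¹)

At 15.0 min this flask's substrates together stand at 26.4%, and its reagent at 26% of its own charge. Moved alone in this flask, reagent has to reach 1.62 M or 2.45 M before the right-handed substrate shifts by 5 points. For a neighbour flask with 4.10 mM of free catalyst I multiply N by 1.71. Added to this flask's end-of-feed reciprocal, that gives a remainder of 18.5%, and that neighbour flask holds 18.0% of substrates together at 15.0 min.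

(The earlier runs and the new flask were generated by integration for an exercise; scatter was added.)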